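**Remark (assumption).** 5,7-Dihydroxychromone (1) is taken as a purchasable compound. The side chain is numbered C1″ (ArCH2), C2″ (stereocentre), C3″H2–C4″H=C5″(C6″H3)C7″H3 (prenyl arm) and C8″(=C9″H2)C10″H3 (isopropenyl).

## The problem

Sophoraflavanone G is a (2S)-5,7,2′,4′-tetrahydroxyflavanone whose phloroglucinol ring A carries an (R)-lavandulyl chain at C8, between O1 and the 7-OH. The stereocentres C2 and C2″ are seven bonds apart across a flat arene, so neither can direct the other, and an error at either gives a diastereomer that is hard to separate. C2″ is an all-carbon stereocentre with three similar arms. The usual answer makes it in a separate C10 synthon with a stoichiometric auxiliary and then forces that β-branched primary electrophile onto a phloroglucinol, where C/O and C6/C8 selectivity are poor. C2 is a benzylic aryl-ether carbon β to the ketone and bears an ortho,para-dioxygenated aryl: base opens ring C to the chalcone and acid ionises C2–O1, so it must be made late, by reagent control, and not be stressed afterwards. The two alkenes add the neighbouring 7-OH under protic or Lewis acid (chroman formation) and exclude hydrogenolysis and boron-halide dealkylation, so the four phenols must be freed last under nearly neutral conditions.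

The feature that is exploited: O7–H is ortho to C8, and C2″ lies between the benzylic C1″ and C8″, an sp2 carbon that is a methylenated acetyl carbon. The six atoms O7–C7–C8–C1″–C2″–C8″ therefore map onto the pyran ring of a 2-hydroxy-2-methylchroman. That ring is the tautomer of an α-(o-hydroxybenzyl) methyl ketone and the formal [4+2] adduct of the C7(=O)/C8(=C1″H2) o-quinone methide with the internal enol of 6-methylhept-5-en-2-one, which supplies eight of the ten chain carbons.

## Retrosynthesis

**17 ⇒ 15 (through 16).** The four O–H bonds are traced back to methoxymethyl ethers. Methyl and benzyl ethers are excluded by the alkenes, acyl groups by the base needed to remove them (ring C opens), and aryl silyl ethers para to the carbonyl are at risk in an aqueous rhodium step. The forward reaction must cleave four aryl MOM ethers without protic acid; silyl triflate/2,2′-bipyridyl does this through the silyl ether 16.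

**15 ⇒ 9 + 14.** The C2–C1′ bond is cut (conjugate arylation of a chromone). The neighbouring cut, O1–C2 (chalcone closure), would form C2 reversibly with no facial bias from the distant C2″ and would require a choice between two ortho hydroxyls for ring closure. In chromone 9 the O1–C8a bond exists already and C2 is created by catalyst control in the last C–C bond formation. The precursor is a flat chromone with one stereocentre plus an arylboronic acid. The forward step needs Re-face delivery of an ortho-alkoxyaryl group to C2 of an electron-rich chromone without base-induced ring opening.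

**14 ⇒ 11 ⇒ 10.** The C–B bond comes from C–Br of 4-bromoresorcinol (10) after MOM protection (11), by bromine–lithium exchange and borylation; the bromide fixes the position that directed lithiation would miss.

**9 ⇒ 8 ⇒ 7.** The ethers go back to the free phenols of 8, and C8″=C9″ is cut to a methyl ketone (Wittig transform). This cut is chosen because a carbonyl at C8″ turns C2″ into an α-carbon, reachable by enamine chemistry. That ketone, with the ortho 7-OH, is the cyclic hemiketal 7. The forward reaction must methylenate without enolising C2″.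

**7 ⇒ 3 + 4 (through 5 and 6), the key disconnection.** The C1″–C2″ bond and the temporary O7–C8″ bond are cut, giving the o-quinone methide 5 (released from ammonium salt 3) and the commodity ketone 4. Against the neighbouring cut C8–C1″ (alkylation or cross-coupling with a preformed chiral C10 unit), this cut builds the chain on the ring, creates C2″ catalytically in the same step, and draws its C8 regiochemistry from the 7-OH. The precursors are achiral and flat; the product has the full carbon skeleton of the side chain less one methylene. The forward step needs reaction at C3 rather than C1 of the ketone, facial control at the nucleophile only, and a methide concentration low enough to avoid oligomerisation.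

**3 ⇒ 2 ⇒ 1.** N-Methylation and a phenol Mannich reaction lead back to 5,7-dihydroxychromone (1); C1″ is a formaldehyde carbon. A symmetric-looking ring A is entered at C8 because the free, acidic 7-OH directs aminomethylation ortho to itself and away from the position flanked by the chelated 5-OH.

## Roads not taken

**Alternative 1:** (the obvious route) Cut C8–C1″ by C-alkylation and O1–C2 by chalcone closure. (S)-Lavandulyl bromide A1 (from an oxazolidinone-directed α-prenylation of a 3-methylbut-2-enoyl imide, reduction and bromination) would alkylate 2,4,6-trihydroxyacetophenone to give A2. Claisen–Schmidt condensation with a protected 2,4-dihydroxybenzaldehyde would give chalcone A3, and oxa-Michael closure the flavanone. It is set aside for four reasons: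
- A1 is a β-branched primary homoallylic halide, slow in SN2, so O-alkylation and polyalkylation of the phloroglucinol compete.
- Closure of A3 must choose between two ortho oxygens.
- C2 forms under thermodynamic control with no bias.
- The C10 unit costs four to five steps and a stoichiometric auxiliary before it meets the arene.

The chosen plan makes the chain from a C8 ketone and two C1 units on the ring and sets both centres by catalysts.

**Alternative 2:** Cut C8–C1″ by sp2–sp3 cross-coupling. 8-Iodo-5,7-bis(methoxymethoxy)chromone A4 and (S)-lavandulylzinc iodide A5 would give 9 by Negishi coupling, followed by the same end game. This keeps the good C2 solution but only moves the C2″ problem into a separate auxiliary-based synthesis of A5. The coupling joins a β-branched alkylzinc to a di-ortho-substituted aryl iodide, where slow transmetalation invites β-hydride elimination and chain isomerisation. Regioselective C8 iodination is a further issue. The step count is higher and the chain is not assembled convergently.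

**Alternative 3:** Cut C2″–C3″. A copper-catalysed enantioselective SN2′ substitution of the 8-[(E)-4-chloro-3-methylbut-2-enyl]chromone A6 with a prenyl-metal would create C2″ and the isopropenyl group together. The idea is attractive (stereocentre made on the ring from an achiral allyl chloride), but a prenyl nucleophile can bond through either terminus, and bonding through its tertiary carbon gives the wrong skeleton. Hard organometallics also attack C2/C4 of the chromone. A6 itself needs C8-prenylation (C/O and C6/C8 issues), allylic oxidation and chlorination. The chosen key step uses a soft enamine nucleophile whose regiochemistry is defined by the carbonyl.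

Key step: step 3

## Route

**Step 1**
Reactants: 1 5,7-dihydroxy-4H-chromen-4-one
Product: 2 8-[(dimethylamino)methyl]-5,7-dihydroxy-4H-chromen-4-one
Conditions: CH2(NMe2)2 (1.05 equiv), 1,4-dioxane, 80 °C, N2 sweep
Reagents that add atoms: N,N,N′,N′-tetramethylmethanediamine CN(C)CN(C)C
Why: Phenol Mannich reaction (ortho-aminomethylation by an aminal); in 5,7-dihydroxy-chromones and -flavones the non-chelated, acidic 7-OH directs the iminium to C8 (ortho to O7, para to the chelated O5), and the zwitterionic product should resist a second substitution.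

**Step 2**
Reactants: 2 8-[(dimethylamino)methyl]-5,7-dihydroxy-4H-chromen-4-one
Product: 3 1-(5,7-dihydroxy-4-oxo-4H-chromen-8-yl)-N,N,N-trimethylmethanaminium iodide
Conditions: MeI (1.5 equiv), acetone, rt, dark
Reagents that add atoms: iodomethane CI
Why: Menshutkin N-methylation of the benzylic tertiary amine, which is far more nucleophilic than the neutral, hydrogen-bonded phenols; the salt releases the o-quinone methide with mild base at or below room temperature and gives off only a tertiary amine.

**Step 3**
Reactants: 3 1-(5,7-dihydroxy-4-oxo-4H-chromen-8-yl)-N,N,N-trimethylmethanaminium iodide; 4 6-methylhept-5-en-2-one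
Product: 7 (9R)-5,8-dihydroxy-8-methyl-9-(3-methylbut-2-en-1-yl)-9,10-dihydro-4H,8H-pyrano[2,3-f]chromen-4-one (cyclic hemiketal; C8 epimers), via o-quinone methide 5 (not isolated), via open-chain keto-phenol 6 (not isolated)
Conditions: 4 (5 equiv), 1-(trans-2-aminocyclohexyl)-3-[3,5-bis(trifluoromethyl)phenyl]thiourea (20 mol%; the enantiomer that gives the 9R hemiketal, see Why), NaHCO3 (solid, 2 equiv), CHCl3, 0 °C → rt; then THF/aq. AcOH
Reagents that add atoms: none
Why: Proposed new method: bicarbonate deprotonates O7–H of the sparingly soluble salt 3 and the betaine loses NMe3 by 1,4-elimination to give o-quinone methide 5 in low stationary concentration, while the primary amine of the catalyst condenses with 4 to a secondary enamine whose C3 adds to the exocyclic C1″ of 5 (Michael addition or asynchronous inverse-demand hetero-Diels–Alder reaction); hydrolysis gives keto-phenol 6, which is taken out of the cycle as hemiketal 7. The closest known reaction types are amine-catalysed enamine additions of aldehydes and cyclic ketones to o-quinone methides generated in situ (formal [4+2] to 2-hydroxychromans), primary-amine–thiourea Michael additions of 2-alkanones that react at the internal α-carbon, and the thermal cycloaddition of preformed enamines with o-quinone methides released from Mannich bases of 7-hydroxy-chromones and -coumarins; new is their combination on an acyclic methyl ketone and an unsubstituted methide, so that the only new stereocentre lies on the nucleophile. The pyran ring (O7, C7, C8, C1″, C2″, C8″) closes by 6-exo-trig attack of O7 on the C8″ iminium or carbonyl (or as the second bond of the [4+2]); this O7–C8″ bond is not in the target and is cut again in step 4. C2″ (C9 of 7) is controlled by the catalyst, whose thiourea N–H bonds hold O7 of 5, the developing phenoxide, so that C1″ is delivered within the complex to one face of the (Z)-enamine; which antipode of the catalyst gives 9R is to be settled by correlation on the first run, both being equally available. Regioselectivity for C3 over C1 of 4 rests on the preference of N–H enamines for the more substituted and more nucleophilic double bond (no A1,3 strain), and chemoselectivity rests on slow release of 5, on the excess of 4 that keeps the amine as imine/enamine and away from N-alkylation, and on NMe3 being unable to form an enamine. The new centre should be configurationally safe because 6 could re-enter the cycle only through a tetrasubstituted enamine and in 7 the carbonyl is masked.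

**Step 4**
Reactants: 7 (9R)-5,8-dihydroxy-8-methyl-9-(3-methylbut-2-en-1-yl)-9,10-dihydro-4H,8H-pyrano[2,3-f]chromen-4-one
Product: 8 5,7-dihydroxy-8-[(2R)-5-methyl-2-(prop-1-en-2-yl)hex-4-en-1-yl]-4H-chromen-4-one
Conditions: Ph3PCH3Br (4.5 equiv), KOt-Bu (4.4 equiv), THF/DMSO, 0 °C → rt; aq. NH4Cl
Reagents that add atoms: methyltriphenylphosphonium bromide C[P+](c1ccccc1)(c1ccccc1)c1ccccc1.[Br-]
Why: Wittig methylenation of a hemiketal through its open form: excess base opens both C8 epimers of 7 to the bis-phenoxide of 6, whose ketone is the only carbonyl electrophilic enough for Ph3P=CH2 (the pyranone carbonyl is a vinylogous ester deactivated further by two phenoxides). C2″ is retained provided olefination outruns enolisation, which the dianionic substrate and low temperature favour.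

**Step 5**
Reactants: 8 5,7-dihydroxy-8-[(2R)-5-methyl-2-(prop-1-en-2-yl)hex-4-en-1-yl]-4H-chromen-4-one
Product: 9 5,7-bis(methoxymethoxy)-8-[(2R)-5-methyl-2-(prop-1-en-2-yl)hex-4-en-1-yl]-4H-chromen-4-one
Conditions: NaH (2.5 equiv), MOMCl (2.5 equiv), DMF, 0 °C → rt
Reagents that add atoms: chloromethyl methyl ether COCCl
Why: Williamson-type O-alkylation of both sodium phenoxides (the chelated 5-OH needs the salt); blocking O5 removes the chelating 5-hydroxy-4-keto site that would bind rhodium, and MOM ethers survive the aqueous arylation.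

**Step 6**
Reactants: 10 4-bromobenzene-1,3-diol
Product: 11 1-bromo-2,4-bis(methoxymethoxy)benzene
Conditions: MOMCl (2.5 equiv), i-Pr2NEt (3 equiv), CH2Cl2, 0 °C → rt
Reagents that add atoms: chloromethyl methyl ether COCCl
Why: Standard acetal protection of both phenols (O-alkylation); the same group is used on ring A, so that one final operation frees all four phenols.

**Step 7**
Reactants: 11 1-bromo-2,4-bis(methoxymethoxy)benzene
Product: 14 [2,4-bis(methoxymethoxy)phenyl]boronic acid, via aryllithium 12 (not isolated), via lithium triisopropoxyborate 13 (not isolated)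
Conditions: n-BuLi (1.05 equiv), THF, −78 °C; B(Oi-Pr)3, −78 °C → rt; AcOH/H2O
Reagents that add atoms: triisopropyl borate CC(C)OB(OC(C)C)OC(C)C; water O
Why: Bromine–lithium exchange and borylation; exchange at −78 °C is faster than deprotonation between the two OMOM groups, so boron enters only at the former C–Br carbon, and the ortho OMOM stabilises 12 by chelation.

**Step 8**
Reactants: 9 5,7-bis(methoxymethoxy)-8-[(2R)-5-methyl-2-(prop-1-en-2-yl)hex-4-en-1-yl]-4H-chromen-4-one; 14 [2,4-bis(methoxymethoxy)phenyl]boronic acid
Product: 15 (2S)-2-[2,4-bis(methoxymethoxy)phenyl]-5,7-bis(methoxymethoxy)-8-[(2R)-5-methyl-2-(prop-1-en-2-yl)hex-4-en-1-yl]-2,3-dihydro-4H-chromen-4-one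
Conditions: 14 (3 equiv), [Rh(OH)(L*)]2 (3 mol% Rh; L* = (S)-configured electron-poor MeO-BIPHEP-type bisphosphine), toluene/H2O 10:1, 30 °C
Reagents that add atoms: none
Why: Rhodium(I)-catalysed enantioselective conjugate addition of an arylboronic acid to a chromone (Hayashi–Miyaura reaction): transmetalation, enantioface-selective carbometalation of C2=C3 and protonolysis of the rhodium enolate. C2 is set by the ligand alone, since C2″ is too far away to interfere; aryl delivery to the Re face of C2 gives 2S, which the (S)-biaryl bisphosphine is expected to do by analogy with 2-cyclohexenone (to be confirmed, the antipode being available). Base-free conditions and low temperature should keep the enolate from β-aryloxide elimination and the product from retro-oxa-Michael opening.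

**Step 9**
Reactants: 15 (2S)-2-[2,4-bis(methoxymethoxy)phenyl]-5,7-bis(methoxymethoxy)-8-[(2R)-5-methyl-2-(prop-1-en-2-yl)hex-4-en-1-yl]-2,3-dihydro-4H-chromen-4-one
Product: 17 sophoraflavanone G (2S)-2-(2,4-dihydroxyphenyl)-5,7-dihydroxy-8-[(2R)-5-methyl-2-(prop-1-en-2-yl)hex-4-en-1-yl]-2,3-dihydro-4H-chromen-4-one, via tetrakis(trimethylsilyl) ether 16 (not isolated)
Conditions: TMSOTf (10 equiv), 2,2′-bipyridyl (15 equiv), MeCN, 0 °C → rt; then H2O
Reagents that add atoms: none
Why: Silyl triflate/2,2′-bipyridyl cleavage of aromatic MOM ethers: each ArOCH2OMe is converted into ArOSiMe3 (16) and an N-(methoxymethyl)bipyridinium salt, and water then frees the phenols. No Brønsted acid or base is present, so the alkenes should not add O7 and C2 should be neither ionised nor opened to the chalcone.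

## Compound list

1 | 5,7-dihydroxy-4H-chromen-4-one | O=c1ccoc2cc(O)cc(O)c12 | starting material
2 | 8-[(dimethylamino)methyl]-5,7-dihydroxy-4H-chromen-4-one | CN(C)Cc1c(O)cc(O)c2c(=O)ccoc12 | intermediate
3 | 1-(5,7-dihydroxy-4-oxo-4H-chromen-8-yl)-N,N,N-trimethylmethanaminium iodide | C[N+](C)(C)Cc1c(O)cc(O)c2c(=O)ccoc12.[I-] | intermediate
4 | 6-methylhept-5-en-2-one | CC(=O)CCC=C(C)C | starting material
5 | 5-hydroxy-8-methylidene-4H-chromene-4,7(8H)-dione (o-quinone methide) | C=C1C(=O)C=C(O)C2=C1OC=CC2=O | intermediate (not isolated)
6 | 8-[(2R)-2-acetyl-5-methylhex-4-en-1-yl]-5,7-dihydroxy-4H-chromen-4-one (open form of 7) | CC(=O)[C@H](CC=C(C)C)Cc1c(O)cc(O)c2c(=O)ccoc12 | intermediate (not isolated)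
7 | (9R)-5,8-dihydroxy-8-methyl-9-(3-methylbut-2-en-1-yl)-9,10-dihydro-4H,8H-pyrano[2,3-f]chromen-4-one (C8 epimers) | CC1(O)Oc2cc(O)c3c(=O)ccoc3c2C[C@H]1CC=C(C)C | intermediate
8 | 5,7-dihydroxy-8-[(2R)-5-methyl-2-(prop-1-en-2-yl)hex-4-en-1-yl]-4H-chromen-4-one | C=C(C)[C@H](CC=C(C)C)Cc1c(O)cc(O)c2c(=O)ccoc12 | intermediate
9 | 5,7-bis(methoxymethoxy)-8-[(2R)-5-methyl-2-(prop-1-en-2-yl)hex-4-en-1-yl]-4H-chromen-4-one | C=C(C)[C@H](CC=C(C)C)Cc1c(OCOC)cc(OCOC)c2c(=O)ccoc12 | intermediate
10 | 4-bromobenzene-1,3-diol | Oc1ccc(Br)c(O)c1 | starting material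
11 | 1-bromo-2,4-bis(methoxymethoxy)benzene | COCOc1ccc(Br)c(OCOC)c1 | intermediate
12 | [2,4-bis(methoxymethoxy)phenyl]lithium | [Li]c1ccc(OCOC)cc1OCOC | intermediate (not isolated)
13 | lithium [2,4-bis(methoxymethoxy)phenyl]tri(propan-2-yloxy)borate | [Li+].CC(C)O[B-](OC(C)C)(OC(C)C)c1ccc(OCOC)cc1OCOC | intermediate (not isolated)
14 | [2,4-bis(methoxymethoxy)phenyl]boronic acid | COCOc1ccc(B(O)O)c(OCOC)c1 | intermediate
15 | (2S)-2-[2,4-bis(methoxymethoxy)phenyl]-5,7-bis(methoxymethoxy)-8-[(2R)-5-methyl-2-(prop-1-en-2-yl)hex-4-en-1-yl]-2,3-dihydro-4H-chromen-4-one | C=C(C)[C@H](CC=C(C)C)Cc1c(OCOC)cc(OCOC)c2c1O[C@H](c1ccc(OCOC)cc1OCOC)CC2=O | intermediate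
16 | (2S)-2-[2,4-bis(trimethylsilyloxy)phenyl]-5,7-bis(trimethylsilyloxy)-8-[(2R)-5-methyl-2-(prop-1-en-2-yl)hex-4-en-1-yl]-2,3-dihydro-4H-chromen-4-one | C=C(C)[C@H](CC=C(C)C)Cc1c(O[Si](C)(C)C)cc(O[Si](C)(C)C)c2c1O[C@H](c1ccc(O[Si](C)(C)C)cc1O[Si](C)(C)C)CC2=O | intermediate (not isolated)
17 | sophoraflavanone G, (2S)-2-(2,4-dihydroxyphenyl)-5,7-dihydroxy-8-[(2R)-5-methyl-2-(prop-1-en-2-yl)hex-4-en-1-yl]-2,3-dihydro-4H-chromen-4-one | C=C(C)[C@H](CC=C(C)C)Cc1c(O)cc(O)c2c1O[C@H](c1ccc(O)cc1O)CC2=O | target

## Step count and least certain steps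

Total: 9 steps. Longest linear sequence: 7 steps (1, 2, 3, 4, 5, 8, 9 from compound 1); the boronic acid branch has 2 steps (6, 7).

**Step 3 (key step, proposed new method).** Most likely failures:
- enamine formation and attack at the methyl terminus of 4 instead of C3;
- weak facial discrimination, since only the nucleophile is prochiral;
- loss of catalyst by N-alkylation with the methide or by conjugate addition to C2 of the pyranone;
- oligomerisation of the methide.

Fallback with known chemistry, setting out from 3 and returning at 7:
- Treat 3 with commercial 5-methylhex-4-enal, (S)-α,α-diphenylprolinol trimethylsilyl ether and solid NaHCO3. This is the known secondary-amine enamine addition of aldehydes to o-quinone methides, where the aldehyde has only one α-position and the usual steric-shielding model predicts the needed sense. It should give the lactol (9R)-5,8-dihydroxy-9-(3-methylbut-2-en-1-yl)-9,10-dihydro-4H,8H-pyrano[2,3-f]chromen-4-one F1.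
- Excess MeMgBr in THF adds to the open aldehyde form to give the carbinol 5,7-dihydroxy-8-[(2R)-2-(1-hydroxyethyl)-5-methylhex-4-en-1-yl]-4H-chromen-4-one F2 (carbinol epimers).
- Buffered Dess–Martin oxidation of the secondary alcohol gives the ketone, which closes to 7.

**Step 8.** Protodeboronation of the ortho,para-dialkoxyarylboronic acid may outrun carbometalation of the electron-rich chromone, and β-aryloxide elimination from the rhodium enolate may open ring C and lead to a second arylation. Fallback from 9, returning at 15, which gives up the conjugate addition for ring closure: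
- Aqueous-ethanolic KOH opens the pyranone by retro-Claisen loss of formate to 1-{2-hydroxy-4,6-bis(methoxymethoxy)-3-[(2R)-5-methyl-2-(prop-1-en-2-yl)hex-4-en-1-yl]phenyl}ethan-1-one F3.
- Claisen–Schmidt condensation with 2,4-bis(methoxymethoxy)benzaldehyde F4 (from 2,4-dihydroxybenzaldehyde, MOMCl, i-Pr2NEt) gives the chalcone (E)-3-[2,4-bis(methoxymethoxy)phenyl]-1-{2-hydroxy-4,6-bis(methoxymethoxy)-3-[(2R)-5-methyl-2-(prop-1-en-2-yl)hex-4-en-1-yl]phenyl}prop-2-en-1-one F5.
- F5 has only one free ortho hydroxyl, so it can close only to the 8-substituted flavanone. Intramolecular oxa-Michael addition under a bifunctional cinchona thiourea, or under NaOAc with chromatographic separation of the C2 epimers (diastereomers because of C2″), gives 15.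

**Step 4.** Enolisation of the ketone by the basic ylide would epimerise C2″, and the ylide could add to the pyranone. Fallback from 7, returning at 9, which avoids base at the ketone stage:
- MOMCl/i-Pr2NEt traps the open form as 8-[(2R)-2-acetyl-5-methylhex-4-en-1-yl]-5-hydroxy-7-(methoxymethoxy)-4H-chromen-4-one F6.
- Non-basic titanium methylenation with the Tebbe reagent at low temperature (ketone before vinylogous ester) gives 5-hydroxy-7-(methoxymethoxy)-8-[(2R)-5-methyl-2-(prop-1-en-2-yl)hex-4-en-1-yl]-4H-chromen-4-one F7.
- NaH/MOMCl gives 9.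

**Step 9.** The silyl triflate may ionise the C2–O1 bond of the electron-rich benzylic ether (epimerisation at C2), adventitious triflic acid may trigger addition of O7 to C8″, or the four ethers may cleave incompletely. Fallback from 8 and 10, returning at 17, which changes the protecting group to one removed by fluoride:
- 8 is silylated (TBSCl, imidazole) to 5,7-bis(tert-butyldimethylsilyloxy)-8-[(2R)-5-methyl-2-(prop-1-en-2-yl)hex-4-en-1-yl]-4H-chromen-4-one F8.
- 10 is silylated to 1-bromo-2,4-bis(tert-butyldimethylsilyloxy)benzene F9 and converted by bromine–lithium exchange and borylation into [2,4-bis(tert-butyldimethylsilyloxy)phenyl]boronic acid F10.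
- The conjugate arylation of step 8 then gives (2S)-2-[2,4-bis(tert-butyldimethylsilyloxy)phenyl]-5,7-bis(tert-butyldimethylsilyloxy)-8-[(2R)-5-methyl-2-(prop-1-en-2-yl)hex-4-en-1-yl]-2,3-dihydro-4H-chromen-4-one F11.
- Et3N·3HF in THF frees 17.

**Step 1.** Aminomethylation may go partly to C6 or occur twice. Fallback from 1, returning at 2, which takes the C8 selectivity from a sigmatropic shift:
- Selective O-allylation of the non-chelated 7-OH (allyl bromide, K2CO3) gives 7-(allyloxy)-5-hydroxy-4H-chromen-4-one F12.
- Aromatic Claisen rearrangement, directed to C8 by the higher double-bond character of C7–C8, gives 8-allyl-5,7-dihydroxy-4H-chromen-4-one F13.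
- Metal-catalysed alkene isomerisation gives 5,7-dihydroxy-8-[(E)-prop-1-en-1-yl]-4H-chromen-4-one F14.
- Ozonolysis with reductive work-up gives 5,7-dihydroxy-4-oxo-4H-chromene-8-carbaldehyde F15.
- Reductive amination with Me2NH/NaBH(OAc)3 gives 2.

## Further compounds

F1 | step 3 | (9R)-5,8-dihydroxy-9-(3-methylbut-2-en-1-yl)-9,10-dihydro-4H,8H-pyrano[2,3-f]chromen-4-one | OC1Oc2cc(O)c3c(=O)ccoc3c2C[C@H]1CC=C(C)C
F2 | step 3 | 5,7-dihydroxy-8-[(2R)-2-(1-hydroxyethyl)-5-methylhex-4-en-1-yl]-4H-chromen-4-one | CC(O)[C@H](CC=C(C)C)Cc1c(O)cc(O)c2c(=O)ccoc12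
F3 | step 8 | 1-{2-hydroxy-4,6-bis(methoxymethoxy)-3-[(2R)-5-methyl-2-(prop-1-en-2-yl)hex-4-en-1-yl]phenyl}ethan-1-one | C=C(C)[C@H](CC=C(C)C)Cc1c(OCOC)cc(OCOC)c(C(C)=O)c1O
F4 | step 8 | 2,4-bis(methoxymethoxy)benzaldehyde | COCOc1ccc(C=O)c(OCOC)c1
F5 | step 8 | (E)-3-[2,4-bis(methoxymethoxy)phenyl]-1-{2-hydroxy-4,6-bis(methoxymethoxy)-3-[(2R)-5-methyl-2-(prop-1-en-2-yl)hex-4-en-1-yl]phenyl}prop-2-en-1-one | C=C(C)[C@H](CC=C(C)C)Cc1c(OCOC)cc(OCOC)c(C(=O)/C=C/c2ccc(OCOC)cc2OCOC)c1O
F6 | step 4 | 8-[(2R)-2-acetyl-5-methylhex-4-en-1-yl]-5-hydroxy-7-(methoxymethoxy)-4H-chromen-4-one | CC(=O)[C@H](CC=C(C)C)Cc1c(OCOC)cc(O)c2c(=O)ccoc12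
F7 | step 4 | 5-hydroxy-7-(methoxymethoxy)-8-[(2R)-5-methyl-2-(prop-1-en-2-yl)hex-4-en-1-yl]-4H-chromen-4-one | C=C(C)[C@H](CC=C(C)C)Cc1c(OCOC)cc(O)c2c(=O)ccoc12
F8 | step 9 | 5,7-bis(tert-butyldimethylsilyloxy)-8-[(2R)-5-methyl-2-(prop-1-en-2-yl)hex-4-en-1-yl]-4H-chromen-4-one | C=C(C)[C@H](CC=C(C)C)Cc1c(O[Si](C)(C)C(C)(C)C)cc(O[Si](C)(C)C(C)(C)C)c2c(=O)ccoc12
F9 | step 9 | 1-bromo-2,4-bis(tert-butyldimethylsilyloxy)benzene | CC(C)(C)[Si](C)(C)Oc1ccc(Br)c(O[Si](C)(C)C(C)(C)C)c1
F10 | step 9 | [2,4-bis(tert-butyldimethylsilyloxy)phenyl]boronic acid | CC(C)(C)[Si](C)(C)Oc1ccc(B(O)O)c(O[Si](C)(C)C(C)(C)C)c1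
F11 | step 9 | (2S)-2-[2,4-bis(tert-butyldimethylsilyloxy)phenyl]-5,7-bis(tert-butyldimethylsilyloxy)-8-[(2R)-5-methyl-2-(prop-1-en-2-yl)hex-4-en-1-yl]-2,3-dihydro-4H-chromen-4-one | C=C(C)[C@H](CC=C(C)C)Cc1c(O[Si](C)(C)C(C)(C)C)cc(O[Si](C)(C)C(C)(C)C)c2c1O[C@H](c1ccc(O[Si](C)(C)C(C)(C)C)cc1O[Si](C)(C)C(C)(C)C)CC2=O
F12 | step 1 | 7-(allyloxy)-5-hydroxy-4H-chromen-4-one | C=CCOc1cc(O)c2c(=O)ccoc2c1
F13 | step 1 | 8-allyl-5,7-dihydroxy-4H-chromen-4-one | C=CCc1c(O)cc(O)c2c(=O)ccoc12
F14 | step 1 | 5,7-dihydroxy-8-[(E)-prop-1-en-1-yl]-4H-chromen-4-one | C/C=C/c1c(O)cc(O)c2c(=O)ccoc12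
F15 | step 1 | 5,7-dihydroxy-4-oxo-4H-chromene-8-carbaldehyde | O=Cc1c(O)cc(O)c2c(=O)ccoc12
A1 | alternative 1 | (S)-lavandulyl bromide, (2S)-1-bromo-5-methyl-2-(prop-1-en-2-yl)hex-4-ene | C=C(C)[C@H](CC=C(C)C)CBr
A2 | alternative 1 | 1-{2,4,6-trihydroxy-3-[(2R)-5-methyl-2-(prop-1-en-2-yl)hex-4-en-1-yl]phenyl}ethan-1-one | C=C(C)[C@H](CC=C(C)C)Cc1c(O)cc(O)c(C(C)=O)c1O
A3 | alternative 1 | (E)-3-[2,4-bis(methoxymethoxy)phenyl]-1-{2-hydroxy-4,6-bis(methoxymethoxy)-3-[(2R)-5-methyl-2-(prop-1-en-2-yl)hex-4-en-1-yl]phenyl}prop-2-en-1-one | C=C(C)[C@H](CC=C(C)C)Cc1c(OCOC)cc(OCOC)c(C(=O)/C=C/c2ccc(OCOC)cc2OCOC)c1O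
A4 | alternative 2 | 8-iodo-5,7-bis(methoxymethoxy)-4H-chromen-4-one | COCOc1cc(OCOC)c2c(=O)ccoc2c1I
A5 | alternative 2 | (S)-lavandulylzinc iodide, [(2S)-5-methyl-2-(prop-1-en-2-yl)hex-4-en-1-yl]zinc iodide | C=C(C)[C@H](CC=C(C)C)C[Zn]I
A6 | alternative 3 | 8-[(2E)-4-chloro-3-methylbut-2-en-1-yl]-5,7-bis(methoxymethoxy)-4H-chromen-4-one | COCOc1cc(OCOC)c2c(=O)ccoc2c1C/C=C(\C)CCl
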